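Hopeafuran is cut across its seven-membered ring at two bonds: the ketone carbon to the CH carbon, and furan carbon C3 to the resorcinol ring carbon. One flask forms both in a [4+3] annulation: a 2-benzylaryl zinc reagent is Negishi-coupled with a 3-iodobenzofuran-4-carbonitrile, and LDA then converts the doubly benzylic CH2 into a carbanion that adds to the nitrile, giving the ketone after acid hydrolysis. The step exploits the peri relation of C3 and the C4 nitrile carbon on the benzofuran, which matches the aryl carbon and the benzylic carbon ortho to it on the resorcinol ring. The stereocentre is set afterwards by catalytic enantioselective protonation of the silyl enol ether; hydrogenolysis ends the route.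

Key step: step 6

Assumption: 1,3-bis(benzyloxy)-5-bromobenzene is taken as commercially available; the sense of induction of the protonation catalyst in step 8 cannot be predicted for this enol ether, so the catalyst is used as the enantiomer found to favour the (S)-ketone.

Step 1
Reactants: 1 3,5-dihydroxybenzonitrile
Product: 2 3,5-bis(benzyloxy)benzonitrile
Conditions: BnBr (2.3 equiv), K2CO3, DMF, 60 °C
Reagents that add atoms: benzyl bromide BrCc1ccccc1
Why: Williamson ether synthesis; both phenoxides should be alkylated cleanly and the nitrile is inert to carbonate.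

Step 2
Reactants: 2 3,5-bis(benzyloxy)benzonitrile
Product: 3 3,5-bis(benzyloxy)-2-iodobenzonitrile
Conditions: NIS (1.05 equiv), TFA (0.3 equiv), MeCN, rt
Reagents that add atoms: N-iodosuccinimide O=C1CCC(=O)N1I
Why: Electrophilic aromatic iodination; C2 is para to one ether and ortho to the other and should be preferred over C4 between the two ethers, as in halogenation of 3,5-dialkoxybenzoyl compounds.

Step 3
Reactants: 3 3,5-bis(benzyloxy)-2-iodobenzonitrile, 4 1-(benzyloxy)-4-ethynylbenzene
Product: 5 3,5-bis(benzyloxy)-2-{[4-(benzyloxy)phenyl]ethynyl}benzonitrile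
Conditions: PdCl2(PPh3)2 (3 mol %), CuI (5 mol %), Et3N, THF, 50 °C
Reagents that add atoms: none
Why: Sonogashira coupling; the aryl iodide is activated by the ortho nitrile, which is small enough not to hinder oxidative addition.

Step 4
Reactants: 5 3,5-bis(benzyloxy)-2-{[4-(benzyloxy)phenyl]ethynyl}benzonitrile
Product: 6 6-(benzyloxy)-2-[4-(benzyloxy)phenyl]-3-iodobenzofuran-4-carbonitrile
Conditions: I2 (2 equiv), CH2Cl2, rt
Reagents that add atoms: iodine II
Why: Electrophilic iodocyclisation of an ortho-alkynyl aryl ether; the ether oxygen next to the alkyne attacks the iodonium ion in a 5-endo-dig manner at the carbon bearing the electron-rich aryl group, and iodide removes the benzyl group from the oxonium ion. A nitrile was chosen at C4 because, unlike an ester or aldehyde, it cannot compete as a nucleophile.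

Step 5
Reactants: 7 1,3-bis(benzyloxy)-5-bromobenzene, 8 [4-(benzyloxy)phenyl]methanol
Product: 9 1,5-bis(benzyloxy)-2-[4-(benzyloxy)benzyl]-3-bromobenzene
Conditions: Bi(OTf)3 (5 mol %), MeNO2, rt, 7 in excess (3 equiv)
Reagents that add atoms: none
Why: Dehydrative Friedel–Crafts benzylation; the 4-alkoxybenzyl cation should attack C2 of 7 (para to one ether, ortho to the other, next to bromine), the same site at which the dimethyl analogue is formylated. Excess 7 suppresses a second benzylation.

Step 6
Reactants: 9 1,5-bis(benzyloxy)-2-[4-(benzyloxy)benzyl]-3-bromobenzene, 6 6-(benzyloxy)-2-[4-(benzyloxy)phenyl]-3-iodobenzofuran-4-carbonitrile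
Product: 14 racemic penta-O-benzylhopeafuran, via aryllithium 10 (not isolated), via arylzinc chloride 11 (not isolated), via biaryl nitrile 12 (not isolated), via cyclic ketimine 13 (not isolated)
Conditions: 9 (1.3 equiv), t-BuLi (2.6 equiv), THF, −78 °C; ZnCl2, −78 °C → rt; then 6, Pd2(dba)3 (2.5 mol %), RuPhos (10 mol %), 60 °C; then LDA (6 equiv), −78 → 0 °C; then 2 M HCl, rt
Reagents that add atoms: water O
Why: Bromine–lithium exchange and transmetalation give arylzinc 11, which undergoes Negishi coupling at the C3–I bond of 6 (oxidative addition to zerovalent palladium, transmetalation, reductive elimination) to form the hindered biaryl bond; LDA then deprotonates the doubly benzylic CH2 of 12, the carbanion adds to the nitrile carbon held peri to it, and acid hydrolyses the resulting aza-enolate to ketone 14. The closest known reactions are Negishi couplings to tri-ortho-substituted biaryls with dialkylbiarylphosphine ligands and the lithium amide-induced cyclisation of 2'-methylbiaryl-2-carbonitriles to 9-aminophenanthrenes, a Thorpe–Ziegler-type lateral metalation and cyclisation. The seven-membered ring is closed in the second stage by 7-exo-dig attack of the benzylic carbanion on the nitrile. The new stereocentre at the CH carbon is formed without control (racemic) because it is enolisable under these conditions; it is set in step 8. The step needs coupling only at C3 and deprotonation only at the CH2 group: 6 carries the only carbon–halogen bond left after the exchange, arylzincs do not add to nitriles, and reversible metalation by LDA in the presence of diisopropylamine should funnel all anions to the far more acidic diarylmethane position, whose cyclisation is irreversible.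

Step 7
Reactants: 14 racemic penta-O-benzylhopeafuran
Product: 15 trimethylsilyl enol ether of 14
Conditions: KHMDS (1.3 equiv), THF, −78 °C; TMSCl (1.5 equiv), −78 °C → rt
Reagents that add atoms: chlorotrimethylsilane C[Si](C)(C)Cl
Why: O-silylation of the potassium enolate of an α,α-diaryl ketone; the ring fixes a single enol ether geometry, which the next step requires.

Step 8
Reactants: 15 trimethylsilyl enol ether of 14
Product: 16 (S)-penta-O-benzylhopeafuran
Conditions: BINOL-derived N-triflyl thiophosphoramide with 3,3'-bis(2,4,6-triisopropylphenyl) groups (5 mol %, the enantiomer that leads to the (S)-ketone), PhOH (1.1 equiv), toluene, rt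
Reagents that add atoms: none
Why: Chiral Brønsted acid-catalysed enantioselective protonation of a silyl enol ether, known for silyl enol ethers of cyclic α-aryl ketones. The catalyst should deliver the proton to one face of the diaryl-substituted carbon inside its chiral pocket, and phenol takes up the silyl group to regenerate the acid. The weakly acidic medium should not epimerise the product.

Step 9
Reactants: 16 (S)-penta-O-benzylhopeafuran
Product: 17 hopeafuran
Conditions: H2 (1 atm), 10% Pd/C, EtOAc/MeOH, rt
Reagents that add atoms: none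
Why: Hydrogenolysis of five aryl benzyl ethers under neutral conditions, chosen so that the enolisable stereocentre meets neither acid nor base; the hindered ketone and the tetrasubstituted furan double bond should survive at 1 atm.

Compound list
1 | 3,5-dihydroxybenzonitrile | N#Cc1cc(O)cc(O)c1 | starting material
2 | 3,5-bis(benzyloxy)benzonitrile | N#Cc1cc(OCc2ccccc2)cc(OCc2ccccc2)c1 | intermediate
3 | 3,5-bis(benzyloxy)-2-iodobenzonitrile | N#Cc1cc(OCc2ccccc2)cc(OCc2ccccc2)c1I | intermediate
4 | 1-(benzyloxy)-4-ethynylbenzene | C#Cc1ccc(OCc2ccccc2)cc1 | starting material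
5 | 3,5-bis(benzyloxy)-2-{[4-(benzyloxy)phenyl]ethynyl}benzonitrile | N#Cc1cc(OCc2ccccc2)cc(OCc2ccccc2)c1C#Cc1ccc(OCc2ccccc2)cc1 | intermediate
6 | 6-(benzyloxy)-2-[4-(benzyloxy)phenyl]-3-iodobenzofuran-4-carbonitrile | N#Cc1cc(OCc2ccccc2)cc2oc(-c3ccc(OCc4ccccc4)cc3)c(I)c12 | intermediate
7 | 1,3-bis(benzyloxy)-5-bromobenzene | Brc1cc(OCc2ccccc2)cc(OCc2ccccc2)c1 | starting material
8 | [4-(benzyloxy)phenyl]methanol | OCc1ccc(OCc2ccccc2)cc1 | starting material
9 | 1,5-bis(benzyloxy)-2-[4-(benzyloxy)benzyl]-3-bromobenzene | Brc1cc(OCc2ccccc2)cc(OCc2ccccc2)c1Cc1ccc(OCc2ccccc2)cc1 | intermediate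
10 | {3,5-bis(benzyloxy)-2-[4-(benzyloxy)benzyl]phenyl}lithium (aryllithium) | [Li]c1cc(OCc2ccccc2)cc(OCc2ccccc2)c1Cc1ccc(OCc2ccccc2)cc1 | intermediate
11 | {3,5-bis(benzyloxy)-2-[4-(benzyloxy)benzyl]phenyl}zinc chloride (arylzinc chloride) | Cl[Zn]c1cc(OCc2ccccc2)cc(OCc2ccccc2)c1Cc1ccc(OCc2ccccc2)cc1 | intermediate
12 | 6-(benzyloxy)-2-[4-(benzyloxy)phenyl]-3-{3,5-bis(benzyloxy)-2-[4-(benzyloxy)benzyl]phenyl}benzofuran-4-carbonitrile (biaryl nitrile) | N#Cc1cc(OCc2ccccc2)cc2oc(-c3ccc(OCc4ccccc4)cc3)c(-c3cc(OCc4ccccc4)cc(OCc4ccccc4)c3Cc3ccc(OCc4ccccc4)cc3)c12 | intermediate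
13 | cyclic ketimine, the C=NH analogue of ketone 14 (racemic) | N=C1c2cc(OCc3ccccc3)cc3oc(-c4ccc(OCc5ccccc5)cc4)c(c23)-c2cc(OCc3ccccc3)cc(OCc3ccccc3)c2C1c1ccc(OCc2ccccc2)cc1 | intermediate
14 | racemic penta-O-benzylhopeafuran (hopeafuran with all five phenols as benzyl ethers) | O=C1c2cc(OCc3ccccc3)cc3oc(-c4ccc(OCc5ccccc5)cc4)c(c23)-c2cc(OCc3ccccc3)cc(OCc3ccccc3)c2C1c1ccc(OCc2ccccc2)cc1 | intermediate
15 | trimethylsilyl enol ether of 14 (C=C between the former carbonyl carbon and the diaryl carbon) | C[Si](C)(C)OC1=C(c2ccc(OCc3ccccc3)cc2)c2c(OCc3ccccc3)cc(OCc3ccccc3)cc2-c2c(-c3ccc(OCc4ccccc4)cc3)oc3cc(OCc4ccccc4)cc1c23 | intermediate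
16 | (S)-penta-O-benzylhopeafuran | O=C1c2cc(OCc3ccccc3)cc3oc(-c4ccc(OCc5ccccc5)cc4)c(c23)-c2cc(OCc3ccccc3)cc(OCc3ccccc3)c2[C@@H]1c1ccc(OCc2ccccc2)cc1 | intermediate
17 | hopeafuran, (S) at the CH carbon | O=C1c2cc(O)cc3oc(-c4ccc(O)cc4)c(c23)-c2cc(O)cc(O)c2[C@@H]1c1ccc(O)cc1 | target

Total step count: 9. Longest linear sequence: 8 steps (steps 1–4 and 6–9).

Steps most likely to fail

Step 6. Lateral metalation may stall in the presence of zinc salts, the amide base may metalate the ring next to the nitrile or add to the nitrile, or coupling at the hindered C3 may be slow. Fallback, from 6 back to 14, closing the ring at the aryl–CH bond instead: Suzuki–Miyaura coupling of 6 with commercial [3,5-bis(benzyloxy)phenyl]boronic acid (Pd(OAc)2, SPhos, K3PO4, toluene/water, 90 °C) gives the 3-arylbenzofuran nitrile F1. DIBAL-H (CH2Cl2, −78 °C, acidic work-up) gives the aldehyde F2. The sulfonium salt F3, made from 4-(benzyloxy)benzyl chloride and tetrahydrothiophene, is converted by KOH in MeCN into its ylide, which turns F2 into the trans-epoxide F4 (Corey–Chaykovsky epoxidation). Bi(OTf)3-catalysed intramolecular Friedel–Crafts opening of the epoxide at the carbon bearing the 4-benzyloxyphenyl group, by the ortho carbon of the resorcinol ring, closes the seven-membered ring to the alcohol F5. Dess–Martin oxidation returns to 14.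

Step 8. Proton transfer to the crowded tetrasubstituted enol ether may show poor facial discrimination, or uncatalysed desilylation by phenol may erode the selectivity. Fallback, from 14 back to 16: dynamic kinetic resolution by asymmetric transfer hydrogenation (RuCl(p-cymene)[(S,S)-TsDPEN], HCO2H/Et3N, DMF, 40 °C; catalyst enantiomer chosen as for step 8), in which triethylamine keeps the unreacted ketone racemising, should give the cis alcohol F6. Dess–Martin oxidation (NaHCO3, CH2Cl2, 0 °C) then restores the ketone without base strong enough to epimerise it.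

Step 5. The benzyl cation may attack the position between the two ethers, benzylate twice, or the acid may shift benzyl ether groups. Fallback, from 7 back to 9: Vilsmeier–Haack formylation (POCl3, DMF, 90 °C) gives the aldehyde F7; 4-(benzyloxy)phenylmagnesium bromide (THF, 0 °C) gives the benzhydrol F8; ionic hydrogenation (Et3SiH, TFA, CH2Cl2, 0 °C) returns to 9.

Further compounds
F1 | step 6 | 3-[3,5-bis(benzyloxy)phenyl]-6-(benzyloxy)-2-[4-(benzyloxy)phenyl]benzofuran-4-carbonitrile | N#Cc1cc(OCc2ccccc2)cc2oc(-c3ccc(OCc4ccccc4)cc3)c(-c3cc(OCc4ccccc4)cc(OCc4ccccc4)c3)c12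
F2 | step 6 | 3-[3,5-bis(benzyloxy)phenyl]-6-(benzyloxy)-2-[4-(benzyloxy)phenyl]benzofuran-4-carbaldehyde | O=Cc1cc(OCc2ccccc2)cc2oc(-c3ccc(OCc4ccccc4)cc3)c(-c3cc(OCc4ccccc4)cc(OCc4ccccc4)c3)c12
F3 | step 6 | 1-[4-(benzyloxy)benzyl]tetrahydrothiophenium chloride | [Cl-].c1ccc(COc2ccc(C[S+]3CCCC3)cc2)cc1
F4 | step 6 | trans-2-[4-(benzyloxy)phenyl]-3-(benzofuran-4-yl)oxirane derived from F2 (racemic, one enantiomer drawn) | c1ccccc1COc1ccc(cc1)[C@H]1O[C@@H]1c1cc(OCc2ccccc2)cc2oc(-c3ccc(OCc4ccccc4)cc3)c(-c3cc(OCc4ccccc4)cc(OCc4ccccc4)c3)c12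
F5 | step 6 | secondary alcohol corresponding to ketone 14, trans expected (racemic, one enantiomer drawn) | O[C@H]1c2cc(OCc3ccccc3)cc3oc(-c4ccc(OCc5ccccc5)cc4)c(c23)-c2cc(OCc3ccccc3)cc(OCc3ccccc3)c2[C@@H]1c1ccc(OCc2ccccc2)cc1
F6 | step 8 | cis alcohol from reduction of 14, (S) at the diaryl carbon | O[C@@H]1c2cc(OCc3ccccc3)cc3oc(-c4ccc(OCc5ccccc5)cc4)c(c23)-c2cc(OCc3ccccc3)cc(OCc3ccccc3)c2[C@@H]1c1ccc(OCc2ccccc2)cc1
F7 | step 5 | 2,4-bis(benzyloxy)-6-bromobenzaldehyde | O=Cc1c(Br)cc(OCc2ccccc2)cc1OCc1ccccc1
F8 | step 5 | [2,4-bis(benzyloxy)-6-bromophenyl][4-(benzyloxy)phenyl]methanol (racemic) | OC(c1ccc(OCc2ccccc2)cc1)c1c(Br)cc(OCc2ccccc2)cc1OCc1ccccc1
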